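The route rests on disconnecting the C7–O bond of the tetrahydrofuran ring C7–O–C9'–C8'–C8 of the furofuran. The precursor is therefore a lariciresinol-type monocycle: the ring C7'–C8'–C8–C9–O with the prenyloxyaryl group on C7', a CH2OH (C9') on C8' and, cis to it, a 4-hydroxy-3-methoxybenzyl group (C7) on C8. The feature exploited is that the para-hydroxyl is free only on the aryl attached to C7, so a flavin-dependent 4-alkylphenol oxidase can dehydrogenate this benzylic CH2 alone to a para-quinone methide, which the C9' hydroxyl traps. One operation forms the C7–O bond, closes the second ring, sets C7 and delivers the target itself.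

Key step: step 13

Remark on the chemistry: lignan locants are used (C7–C9 for the half with the free phenol, primed locants for the prenyloxy half); the configurations are taken as drawn, (7R,7'R,8S,8'S) for the target; 17 is carried on as a mixture of C7' epimers because that centre is ionised in step 11.

**Step 1**
Reactants: 1 furfural
Product: 3 5-hydroxyfuran-2(5H)-one (racemic), via furan endoperoxide 2 (not isolated)
Conditions: O2, hν (visible), rose bengal (cat.), MeOH, rt
Reagents that add atoms: oxygen, O=O
Why: Dye-sensitised photooxygenation, in which singlet oxygen adds to the furan diene in a [4+2] cycloaddition to give 2 and methanolysis then expels the formyl carbon as methyl formate, leaving the hydroxybutenolide.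

**Step 2**
Reactants: 3 5-hydroxyfuran-2(5H)-one; 4 (+)-menthol
Product: 5 (5S)-5-[(1S,2R,5S)-menthyloxy]furan-2(5H)-one
Conditions: CSA (cat.), toluene, reflux, Dean–Stark; crystallisation from petroleum ether, −20 °C; mother liquor re-equilibrated with CSA and recrystallised
Reagents that add atoms: none
Why: Acid-catalysed acetalisation of the pseudo-acid gives both C5 epimers, which interconvert under the acid, and the (5S) diastereomer of the (+)-menthyl series crystallises, so C5 is set by crystallisation-driven diastereomer selection.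

**Step 3**
Reactants: 6 vanillin; 7 1,3-propanedithiol
Product: 8 4-(1,3-dithian-2-yl)-2-methoxyphenol
Conditions: BF3·OEt2 (cat.), CH2Cl2, 0 °C to rt
Reagents that add atoms: none
Why: Lewis-acid-catalysed dithioacetalisation of an aromatic aldehyde, done before the prenyl group is introduced so that the acid-sensitive allylic ether never meets BF3 and thiol together.

**Step 4**
Reactants: 8 4-(1,3-dithian-2-yl)-2-methoxyphenol
Product: 9 2-[3-methoxy-4-(3-methylbut-2-enyloxy)phenyl]-1,3-dithiane
Conditions: prenyl bromide, K2CO3, acetone, reflux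
Reagents that add atoms: prenyl bromide (1-bromo-3-methylbut-2-ene), CC(C)=CCBr
Why: Williamson ether synthesis, in which the phenoxide (the only site carbonate deprotonates) displaces the allylic bromide far faster than the thioacetal sulfur atoms react.

**Step 5**
Reactants: 6 vanillin
Product: 10 3-methoxy-4-(triisopropylsilyloxy)benzaldehyde
Conditions: TIPSCl, imidazole, DMF, rt
Reagents that add atoms: triisopropylsilyl chloride, CC(C)[Si](Cl)(C(C)C)C(C)C
Why: Standard phenol silylation, with TIPS chosen because the aryl silyl ether should survive organolithium, hydride and weak acid and is later removed by fluoride without touching the prenyl ether.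

**Step 6**
Reactants: 10 3-methoxy-4-(triisopropylsilyloxy)benzaldehyde
Product: 11 [3-methoxy-4-(triisopropylsilyloxy)phenyl]methanol
Conditions: NaBH4, MeOH, 0 °C
Reagents that add atoms: none
Why: Borohydride reduction of an aromatic aldehyde to the benzylic alcohol.

**Step 7**
Reactants: 11 [3-methoxy-4-(triisopropylsilyloxy)phenyl]methanol
Product: 12 4-(bromomethyl)-2-methoxy-1-(triisopropylsilyloxy)benzene
Conditions: PBr3, Et2O, 0 °C; used without chromatography
Reagents that add atoms: phosphorus tribromide, BrP(Br)Br
Why: Bromination of an electron-rich benzylic alcohol through its phosphite ester (SN2 by bromide), with the phenol oxygen silylated so that no quinone methide can form.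

**Step 8**
Reactants: 9 2-[3-methoxy-4-(3-methylbut-2-enyloxy)phenyl]-1,3-dithiane; 5 (5S)-5-[(1S,2R,5S)-menthyloxy]furan-2(5H)-one; 12 4-(bromomethyl)-2-methoxy-1-(triisopropylsilyloxy)benzene
Product: 15 (3S,4S,5S)-3-[3-methoxy-4-(triisopropylsilyloxy)benzyl]-4-{2-[3-methoxy-4-(3-methylbut-2-enyloxy)phenyl]-1,3-dithian-2-yl}-5-[(1S,2R,5S)-menthyloxy]dihydrofuran-2(3H)-one, via lithiated dithiane 13 (not isolated), via lactone lithium enolate 14 (not isolated)
Conditions: n-BuLi, THF, −78 °C; then 5, −78 °C; then 12, DMPU, −78 to −20 °C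
Reagents that add atoms: none
Why: Tandem Michael addition–enolate alkylation with a Corey–Seebach acyl anion equivalent, in which 13 adds to C4 of the butenolide anti to the C5 menthyloxy group and enolate 14 is benzylated at C3 anti to the new C4 substituent, so the acetal centre sets C8' and C8' sets C8 (trans).

**Step 9**
Reactants: 15 the dithianyl lactone of step 8
Product: 16 (3S,4S,5S)-3-[3-methoxy-4-(triisopropylsilyloxy)benzyl]-4-[3-methoxy-4-(3-methylbut-2-enyloxy)benzoyl]-5-[(1S,2R,5S)-menthyloxy]dihydrofuran-2(3H)-one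
Conditions: MeI, CaCO3, MeCN–H2O (4:1), 45 °C
Reagents that add atoms: water, O
Why: Alkylative hydrolysis of the dithioketal (S-methylation, then hydrolysis of the sulfonium) under buffered, metal-free, non-oxidising conditions that should spare the prenyl alkene, the electron-rich arenes and the acetal, with C8' remaining in its preferred all-trans arrangement.

**Step 10**
Reactants: 16 the keto lactone of step 9
Product: 17 (2S,3S)-2-{hydroxy[3-methoxy-4-(3-methylbut-2-enyloxy)phenyl]methyl}-3-[3-methoxy-4-(triisopropylsilyloxy)benzyl]butane-1,4-diol (C7' epimers)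
Conditions: LiAlH4, THF, 0 °C to rt; Rochelle salt work-up
Reagents that add atoms: none
Why: Global hydride reduction, in which the aryl ketone gives the benzylic alcohol and the alkoxy lactone (a masked aldehyde-acid) is opened and reduced at C9 and C9' to the 1,4-diol with release of recoverable menthol, C8 and C8' being untouched.

**Step 11**
Reactants: 17 the triol of step 10
Product: 18 [(2R,3S,4S)-2-[3-methoxy-4-(3-methylbut-2-enyloxy)phenyl]-4-[3-methoxy-4-(triisopropylsilyloxy)benzyl]tetrahydrofuran-3-yl]methanol
Conditions: CSA (10 mol %), CH2Cl2, 0 °C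
Reagents that add atoms: none
Why: SN1 cycloetherification, in which the para-alkoxybenzylic alcohol at C7' ionises under catalytic weak acid and the C9 hydroxyl closes the five-membered ring (the C9' hydroxyl could only form an oxetane), both C7' epimers converging on the 2,3-trans ether favoured for a reversibly formed benzylic ether, while the mild acid should spare the prenyl ether and keep oxygen capture ahead of Friedel–Crafts closure by the guaiacyl ring.

**Step 12**
Reactants: 18 the silyl ether of step 11
Product: 19 [(2R,3S,4S)-4-(4-hydroxy-3-methoxybenzyl)-2-[3-methoxy-4-(3-methylbut-2-enyloxy)phenyl]tetrahydrofuran-3-yl]methanol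
Conditions: TBAF, AcOH, THF, 0 °C
Reagents that add atoms: none
Why: Fluoride-mediated cleavage of the aryl silyl ether, which frees the guaiacyl phenol without affecting the prenyl ether, the primary alcohol or the benzylic ether.

**Step 13**
Reactants: 19 the lariciresinol-type phenol of step 12
Product: 21 2-methoxy-4-[(1R,3aS,4R,6aS)-4-[3-methoxy-4-(3-methylbut-2-enyloxy)phenyl]tetrahydro-1H,3H-furo[3,4-c]furan-1-yl]phenol, via para-quinone methide 20 (not isolated)
Conditions: FAD-dependent 4-alkylphenol oxidase of the vanillyl-alcohol oxidase family (eugenol oxidase variant chosen by screening), air, KPi buffer pH 7.5, 10% DMSO, 25 °C; stopped when 19 is consumed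
Reagents that add atoms: none
Why: Proposed new method: the enzyme binds the guaiacyl unit as its phenolate and passes hydride from the benzylic C7–H to the flavin, giving para-quinone methide 20, whose exocyclic C7 is attacked by the C9' hydroxyl with rearomatisation, while O2 reoxidises the reduced flavin and makes the sequence irreversible. The closest known reaction type is the oxidation of 4-alkylphenols by vanillyl-alcohol-oxidase-type flavoenzymes, where the enzyme-bound quinone methide is trapped by water; here an internal alcohol replaces water, which has not been shown for this substrate class. The ring C7–O–C9'–C8'–C8 closes by 5-exo-trig oxa-conjugate addition and can only be cis-fused to the existing ring. The C7 stereocentre is controlled by the C8 and C8' centres, since addition through the transition state that places the aryl on the convex face of the forming bicycle should give the (7R) ether, and the active site, which shields one face of the methide, is expected to reinforce this. The step needs site selectivity, which the substrate secures because only the C7 aryl carries the free para-hydroxyl the enzyme requires, so the prenyloxy ring, its benzylic C7'–H and the prenyl alkene should stay unoxidised. It also needs chemoselectivity against a second dehydrogenation at the new C7–H, to be secured by stopping at full consumption of 19 and by choosing a variant that turns over the secondary benzylic ether slowly.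

**Compound list**

1 | furfural | O=Cc1ccco1 | starting material
2 | 1-formyl-2,3,7-trioxabicyclo[2.2.1]hept-5-ene (furan endoperoxide, formed in situ, not isolated) | O=CC12OOC(O1)C=C2 | intermediate
3 | 5-hydroxyfuran-2(5H)-one (racemic) | O=C1C=CC(O)O1 | intermediate
4 | (+)-menthol, (1S,2R,5S)-2-isopropyl-5-methylcyclohexan-1-ol | CC(C)[C@H]1CC[C@H](C)C[C@@H]1O | starting material
5 | (5S)-5-[(1S,2R,5S)-menthyloxy]furan-2(5H)-one | O=C1C=C[C@@H](O[C@H]2C[C@@H](C)CC[C@@H]2C(C)C)O1 | intermediate
6 | vanillin | COc1cc(C=O)ccc1O | starting material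
7 | 1,3-propanedithiol | SCCCS | starting material
8 | 4-(1,3-dithian-2-yl)-2-methoxyphenol | COc1cc(C2SCCCS2)ccc1O | intermediate
9 | 2-[3-methoxy-4-(3-methylbut-2-enyloxy)phenyl]-1,3-dithiane | COc1cc(C2SCCCS2)ccc1OCC=C(C)C | intermediate
10 | 3-methoxy-4-(triisopropylsilyloxy)benzaldehyde | COc1cc(C=O)ccc1O[Si](C(C)C)(C(C)C)C(C)C | intermediate
11 | [3-methoxy-4-(triisopropylsilyloxy)phenyl]methanol | COc1cc(CO)ccc1O[Si](C(C)C)(C(C)C)C(C)C | intermediate
12 | 4-(bromomethyl)-2-methoxy-1-(triisopropylsilyloxy)benzene | COc1cc(CBr)ccc1O[Si](C(C)C)(C(C)C)C(C)C | intermediate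
13 | 2-lithio-2-[3-methoxy-4-(3-methylbut-2-enyloxy)phenyl]-1,3-dithiane (formed in situ, not isolated) | [Li]C1(c2ccc(OCC=C(C)C)c(OC)c2)SCCCS1 | intermediate
14 | lithium enolate of (4S,5S)-4-(2-aryl-1,3-dithian-2-yl)-5-menthyloxydihydrofuran-2(3H)-one (formed in situ, not isolated) | [Li]OC1=C[C@H](C2(c3ccc(OCC=C(C)C)c(OC)c3)SCCCS2)[C@@H](O[C@H]2C[C@@H](C)CC[C@@H]2C(C)C)O1 | intermediate
15 | (3S,4S,5S)-3-[3-methoxy-4-(triisopropylsilyloxy)benzyl]-4-{2-[3-methoxy-4-(3-methylbut-2-enyloxy)phenyl]-1,3-dithian-2-yl}-5-[(1S,2R,5S)-menthyloxy]dihydrofuran-2(3H)-one | O=C1O[C@H](O[C@H]2C[C@@H](C)CC[C@@H]2C(C)C)[C@@H](C2(c3ccc(OCC=C(C)C)c(OC)c3)SCCCS2)[C@@H]1Cc1ccc(O[Si](C(C)C)(C(C)C)C(C)C)c(OC)c1 | intermediate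
16 | (3S,4S,5S)-3-[3-methoxy-4-(triisopropylsilyloxy)benzyl]-4-[3-methoxy-4-(3-methylbut-2-enyloxy)benzoyl]-5-[(1S,2R,5S)-menthyloxy]dihydrofuran-2(3H)-one | O=C1O[C@H](O[C@H]2C[C@@H](C)CC[C@@H]2C(C)C)[C@@H](C(=O)c2ccc(OCC=C(C)C)c(OC)c2)[C@@H]1Cc1ccc(O[Si](C(C)C)(C(C)C)C(C)C)c(OC)c1 | intermediate
17 | (2S,3S)-2-{hydroxy[3-methoxy-4-(3-methylbut-2-enyloxy)phenyl]methyl}-3-[3-methoxy-4-(triisopropylsilyloxy)benzyl]butane-1,4-diol (C7' epimers) | OC[C@@H](C(O)c1ccc(OCC=C(C)C)c(OC)c1)[C@H](Cc1ccc(O[Si](C(C)C)(C(C)C)C(C)C)c(OC)c1)CO | intermediate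
18 | [(2R,3S,4S)-2-[3-methoxy-4-(3-methylbut-2-enyloxy)phenyl]-4-[3-methoxy-4-(triisopropylsilyloxy)benzyl]tetrahydrofuran-3-yl]methanol | OC[C@@H]1[C@H](Cc2ccc(O[Si](C(C)C)(C(C)C)C(C)C)c(OC)c2)CO[C@H]1c1ccc(OCC=C(C)C)c(OC)c1 | intermediate
19 | [(2R,3S,4S)-4-(4-hydroxy-3-methoxybenzyl)-2-[3-methoxy-4-(3-methylbut-2-enyloxy)phenyl]tetrahydrofuran-3-yl]methanol (precursor of the key step) | OC[C@@H]1[C@H](Cc2ccc(O)c(OC)c2)CO[C@H]1c1ccc(OCC=C(C)C)c(OC)c1 | intermediate
20 | para-quinone methide of 19 at C7, configuration at C7', C8', C8 as in 19 (enzyme-bound, not isolated) | OC[C@@H]1[C@H](C=C2C=CC(=O)C(OC)=C2)CO[C@H]1c1ccc(OCC=C(C)C)c(OC)c1 | intermediate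
21 | 2-methoxy-4-[(1R,3aS,4R,6aS)-4-[3-methoxy-4-(3-methylbut-2-enyloxy)phenyl]tetrahydro-1H,3H-furo[3,4-c]furan-1-yl]phenol, (7R,7'R,8S,8'S) | COc1cc([C@@H]2OC[C@@H]3[C@H]2CO[C@H]3c2ccc(OCC=C(C)C)c(OC)c2)ccc1O | target

**Step count and risks**

Total step count: 13. Longest linear sequence: 9 steps (6 → 10 → 11 → 12 → 15 → 16 → 17 → 18 → 19 → 21; steps 5–13).

Steps most likely to fail:

1. Step 13 (proposed new method). The lignan-sized phenol may not bind or turn over. A second dehydrogenation at the new benzylic ether C7–H may open the ring again. Water may capture the methide, or it may tautomerise to the C7=C8 alkene. Facial selectivity at C7 may be incomplete. The fallback uses known chemistry, the tandem conjugate addition–aldol on the menthyloxybutenolide followed by acid-promoted double benzylic cycloetherification of a tetraol, and brings in the C7 oxygen at the carbinol level so that no late oxidation is needed. It sets out from enolate 14 (generated from 9 and 5 as in step 8) and aldehyde 10 and comes back at 21. Enolate 14 is trapped at −78 °C with 10 in place of bromide 12, the aldehyde entering anti to the dithianyl group, to give the aldol adduct F1 as carbinol epimers. MeI/CaCO3 in aqueous MeCN unmasks the ketone to give the keto lactone F2. LiAlH4 in THF gives the tetraol F3. Catalytic CSA in CH2Cl2 ionises both benzylic alcohols, and capture by the C9 and C9' hydroxyls should give the silyl ether of the target F4 as the cis-fused di-exo furofuran expected under equilibrating conditions. TBAF/AcOH then gives 21.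

2. Step 9. S-Methylation at the crowded quaternary thioketal carbon may stall. The unmasked ketone sits β to the acylal oxygen, so β-elimination and epimerisation at C8' may erode the material. The fallback changes the order of the redox events so that the ketone is never unmasked next to the lactone; it sets out from 15 and comes back at 17. Lactone 15 is first reduced with LiAlH4 (THF, 0 °C) to the dithiane diol F5. MeI/CaCO3 then cleaves the thioketal to the hydroxy ketone F6, which is held as its five-membered hemiketal with the C9 hydroxyl. NaBH4 in MeOH reduces it to triol 17.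

3. Step 8. Alkylation of the hindered enolate may be slow, so that proton transfer, O-alkylation or decay of the labile silyloxybenzyl bromide competes in the one-pot three-component coupling. The fallback decouples the two C–C bond formations; it sets out from 13 and 5 and comes back at 15. The conjugate addition is run alone and quenched with aqueous NH4Cl to give the 1,4-adduct F7, which is purified. Its enolate is then regenerated with LDA (THF, −78 °C), free of excess dithiane anion, and alkylated with 12 in the presence of DMPU, which should give 15 by the usual trans-selective alkylation of a β-substituted butyrolactone enolate.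

**Further compounds**

F1 | step 13 | (3R,4S,5S)-3-{hydroxy[3-methoxy-4-(triisopropylsilyloxy)phenyl]methyl}-4-{2-[3-methoxy-4-(3-methylbut-2-enyloxy)phenyl]-1,3-dithian-2-yl}-5-[(1S,2R,5S)-menthyloxy]dihydrofuran-2(3H)-one (carbinol epimers) | O=C1O[C@H](O[C@H]2C[C@@H](C)CC[C@@H]2C(C)C)[C@@H](C2(c3ccc(OCC=C(C)C)c(OC)c3)SCCCS2)[C@@H]1C(O)c1ccc(O[Si](C(C)C)(C(C)C)C(C)C)c(OC)c1
F2 | step 13 | (3R,4S,5S)-3-{hydroxy[3-methoxy-4-(triisopropylsilyloxy)phenyl]methyl}-4-[3-methoxy-4-(3-methylbut-2-enyloxy)benzoyl]-5-[(1S,2R,5S)-menthyloxy]dihydrofuran-2(3H)-one (carbinol epimers) | O=C1O[C@H](O[C@H]2C[C@@H](C)CC[C@@H]2C(C)C)[C@@H](C(=O)c2ccc(OCC=C(C)C)c(OC)c2)[C@@H]1C(O)c1ccc(O[Si](C(C)C)(C(C)C)C(C)C)c(OC)c1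
F3 | step 13 | (8S,8'S)-2-{hydroxy[3-methoxy-4-(3-methylbut-2-enyloxy)phenyl]methyl}-3-{hydroxy[3-methoxy-4-(triisopropylsilyloxy)phenyl]methyl}butane-1,4-diol (C7 and C7' epimers) | OC[C@@H](C(O)c1ccc(OCC=C(C)C)c(OC)c1)[C@H](C(O)c1ccc(O[Si](C(C)C)(C(C)C)C(C)C)c(OC)c1)CO
F4 | step 13 | triisopropylsilyl ether of 21 at the phenol oxygen, (7R,7'R,8S,8'S) | COc1cc([C@@H]2OC[C@@H]3[C@H]2CO[C@H]3c2ccc(OCC=C(C)C)c(OC)c2)ccc1O[Si](C(C)C)(C(C)C)C(C)C
F5 | step 9 | (2S,3S)-2-{2-[3-methoxy-4-(3-methylbut-2-enyloxy)phenyl]-1,3-dithian-2-yl}-3-[3-methoxy-4-(triisopropylsilyloxy)benzyl]butane-1,4-diol | OC[C@@H](C1(c2ccc(OCC=C(C)C)c(OC)c2)SCCCS1)[C@H](Cc1ccc(O[Si](C(C)C)(C(C)C)C(C)C)c(OC)c1)CO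
F6 | step 9 | (2S,3S)-2-(hydroxymethyl)-1-[3-methoxy-4-(3-methylbut-2-enyloxy)phenyl]-3-[3-methoxy-4-(triisopropylsilyloxy)benzyl]-4-hydroxybutan-1-one (open form of the cyclic hemiketal) | OC[C@@H](C(=O)c1ccc(OCC=C(C)C)c(OC)c1)[C@H](Cc1ccc(O[Si](C(C)C)(C(C)C)C(C)C)c(OC)c1)CO
F7 | step 8 | (4S,5S)-4-{2-[3-methoxy-4-(3-methylbut-2-enyloxy)phenyl]-1,3-dithian-2-yl}-5-[(1S,2R,5S)-menthyloxy]dihydrofuran-2(3H)-one | O=C1C[C@H](C2(c3ccc(OCC=C(C)C)c(OC)c3)SCCCS2)[C@@H](O[C@H]2C[C@@H](C)CC[C@@H]2C(C)C)O1
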